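**Strategy.** The pyran ring is opened between C4 (the benzylic CH2) and C4a (the aromatic carbon). On that ring the C3–O bond and the C4–aryl bond sit on neighbouring carbons, so both are traced back to one terminal alkene: the vinyl group of (R)-linalool, whose carbinol carbon already is C2 with its methyl group and six-carbon side chain. After O-arylation with a 2-bromo-4-(methoxycarbonyl)phenyl group, one flask operation does a platinum-catalysed asymmetric diboration of the vinyl group, an intramolecular Suzuki–Miyaura coupling of the primary boronate with the aryl bromide (ring closure) and oxidation of the secondary boronate to the C3 hydroxyl. Acetylation and a selenium-mediated allylic transposition of the prenyl terminus finish the synthesis.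

Key step: step 3

Assumption: commercial (R)-(−)-linalool of high enantiomeric purity supplies C2, and the sense of induction of the platinum/TADDOL-phosphonite diboration is taken by analogy with simple 1-alkenes, so the ligand antipode written below as the (R,R)-form is meant to be the one that gives the (3R) boronate; should the sense be opposite, the (S,S)-ligand is used.

**Step 1**
Reactants: 1 methyl 3-bromo-4-iodobenzoate; 2 1,3,5-trimethoxybenzene
Product: 4 [2-bromo-4-(methoxycarbonyl)phenyl](2,4,6-trimethoxyphenyl)iodonium tosylate, via hydroxy(tosyloxy)iodoarene 3 (not isolated)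
Conditions: mCPBA, TsOH·H2O, MeCN, 77 °C; then 2, 77 °C
Reagents that add atoms: p-toluenesulfonic acid monohydrate, Cc1ccc(S(=O)(=O)O)cc1.O
Why: The peracid oxidises the aryl iodide to the trivalent-iodine [hydroxy(tosyloxy)iodo]arene 3, which attacks the electron-rich trimethoxybenzene by electrophilic aromatic substitution (one-pot diaryliodonium salt synthesis), the trimethoxyphenyl group serving as the ligand that is not transferred later.

**Step 2**
Reactants: 5 (R)-(−)-linalool; 4 [2-bromo-4-(methoxycarbonyl)phenyl](2,4,6-trimethoxyphenyl)iodonium tosylate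
Product: 7 methyl 3-bromo-4-{[(3R)-3,7-dimethylocta-1,6-dien-3-yl]oxy}benzoate, via sodium (R)-linaloolate 6 (not isolated)
Conditions: NaN(SiMe3)2, toluene, 0 °C; then 4, 0 °C to rt
Reagents that add atoms: none
Why: Metal-free O-arylation of a tertiary alkoxide with a diaryliodonium salt (ligand exchange at trivalent iodine, then ipso ligand coupling) should transfer the electron-poor, ortho-substituted benzoate ring in preference to the trimethoxyphenyl ligand; the tertiary alkoxide cannot be oxidised, the coupling is fast enough to outrun attack on the methyl ester, and the C–O bond of linalool is untouched, so C2 keeps its (R) configuration.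

**Step 3**
Reactants: 7 methyl 3-bromo-4-{[(3R)-3,7-dimethylocta-1,6-dien-3-yl]oxy}benzoate
Product: 10 methyl (2R,3R)-3-hydroxy-2-methyl-2-(4-methylpent-3-en-1-yl)-3,4-dihydro-2H-chromene-6-carboxylate, via vicinal bis(boronate) 8 (not isolated), via 3-borylchroman 9 (not isolated)
Conditions: Pt(dba)3 (cat.), (R,R)-3,5-diisopropylphenyl-TADDOL phenylphosphonite (cat.), B2pin2, THF, 60 °C; then Pd(OAc)2, RuPhos, K3PO4, THF/H2O, 70 °C; then 30% H2O2, 0 °C to rt
Reagents that add atoms: hydrogen peroxide, OO
Why: Zerovalent platinum adds B2pin2 oxidatively, the vinyl group inserts into a Pt–B bond in the stereodetermining step and reductive elimination gives the vicinal bis(boronate) 8 by syn addition; zerovalent palladium then inserts into the C–Br bond, the primary C–B bond transmetalates under base, C(sp2)–C(sp3) reductive elimination forms the aryl–CH2 bond, and peroxide finally oxidises the remaining secondary C–B bond with retention. The closest known reaction type is the one-pot enantioselective diboration / Suzuki–Miyaura cross-coupling / oxidation cascade of 1-alkenes, run here intramolecularly as a B-alkyl Suzuki–Miyaura ring closure. The pyran ring is closed as a six-membered ring by reductive elimination from a seven-membered aryl(alkyl)palladacycle; closure through the secondary boronate would give a five-membered ring at a neopentyl carbon and is disfavoured by the slow transmetalation of secondary alkylboronates. The new stereocentre C3 is set in the diboration by the chiral phosphonite ligand on platinum (catalyst control, since the methyl and alkyl arms on the neighbouring quaternary C2 differ little) and is carried unchanged through coupling and oxidation. The step needs chemoselectivity for the monosubstituted vinyl group over the trisubstituted 6,7-alkene, which the platinum diboration secures because it accepts only terminal monosubstituted alkenes, and survival of the methyl ester, which K3PO4 in place of hydroxide is meant to secure.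

**Step 4**
Reactants: 10 methyl (2R,3R)-3-hydroxy-2-methyl-2-(4-methylpent-3-en-1-yl)-3,4-dihydro-2H-chromene-6-carboxylate
Product: 11 methyl (2R,3R)-3-acetoxy-2-methyl-2-(4-methylpent-3-en-1-yl)-3,4-dihydro-2H-chromene-6-carboxylate
Conditions: Ac2O, pyridine, DMAP (cat.), CH2Cl2, 0 °C to rt
Reagents that add atoms: acetic anhydride, CC(=O)OC(C)=O
Why: DMAP-catalysed acylation (nucleophilic catalysis) of the only hydroxyl group should go cleanly despite the neighbouring quaternary carbon, and no stereocentre is touched.

**Step 5**
Reactants: 11 methyl (2R,3R)-3-acetoxy-2-methyl-2-(4-methylpent-3-en-1-yl)-3,4-dihydro-2H-chromene-6-carboxylate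
Product: 14 target methyl (2R,3R)-3-acetoxy-2-[(2E)-4-hydroxy-4-methylpent-2-en-1-yl]-2-methyl-3,4-dihydro-2H-chromene-6-carboxylate, via β-hydroxy selenide 12 (not isolated), via selenoxide 13 (not isolated)
Conditions: N-(phenylselanyl)phthalimide, H2O, camphorsulfonic acid (cat.), CH2Cl2, rt; then 30% H2O2, pyridine, 0 °C to rt
Reagents that add atoms: water, O
Why: Electrophilic hydroxyselenation of the trisubstituted alkene (seleniranium ion opened by water at the tertiary carbon, Markovnikov) followed by oxidation and selenoxide syn-elimination, which can only take a hydrogen from the ring-side CH2 because the carbinol carbon bears none, should give the (E)-allylic tertiary alcohol with the double bond moved by one position; acetate, methyl ester and the electron-poor arene are inert to the selenium electrophile.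

**Compound list**
1 | methyl 3-bromo-4-iodobenzoate | COC(=O)c1ccc(I)c(Br)c1 | starting material
2 | 1,3,5-trimethoxybenzene | COc1cc(OC)cc(OC)c1 | starting material
3 | methyl 3-bromo-4-[hydroxy(tosyloxy)iodo]benzoate | COC(=O)c1ccc(I(O)OS(=O)(=O)c2ccc(C)cc2)c(Br)c1 | intermediate
4 | [2-bromo-4-(methoxycarbonyl)phenyl](2,4,6-trimethoxyphenyl)iodonium tosylate | COC(=O)c1ccc([I+]c2c(OC)cc(OC)cc2OC)c(Br)c1.Cc1ccc(S(=O)(=O)[O-])cc1 | intermediate
5 | (R)-(−)-linalool, (3R)-3,7-dimethylocta-1,6-dien-3-ol | CC(C)=CCC[C@@](C)(O)C=C | starting material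
6 | sodium (3R)-3,7-dimethylocta-1,6-dien-3-olate | CC(C)=CCC[C@@](C)([O-])C=C.[Na+] | intermediate
7 | methyl 3-bromo-4-{[(3R)-3,7-dimethylocta-1,6-dien-3-yl]oxy}benzoate | CC(C)=CCC[C@@](C)(Oc1ccc(C(=O)OC)cc1Br)C=C | intermediate
8 | methyl 3-bromo-4-{[(2R,3R)-3,7-dimethyl-1,2-bis(4,4,5,5-tetramethyl-1,3,2-dioxaborolan-2-yl)oct-6-en-3-yl]oxy}benzoate | COC(=O)c1ccc(O[C@](C)(CCC=C(C)C)[C@@H](CB2OC(C)(C)C(C)(C)O2)B2OC(C)(C)C(C)(C)O2)c(Br)c1 | intermediate
9 | methyl (2R,3R)-2-methyl-2-(4-methylpent-3-en-1-yl)-3-(4,4,5,5-tetramethyl-1,3,2-dioxaborolan-2-yl)-3,4-dihydro-2H-chromene-6-carboxylate | COC(=O)c1ccc2c(c1)C[C@@H](B3OC(C)(C)C(C)(C)O3)[C@@](C)(CCC=C(C)C)O2 | intermediate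
10 | methyl (2R,3R)-3-hydroxy-2-methyl-2-(4-methylpent-3-en-1-yl)-3,4-dihydro-2H-chromene-6-carboxylate | COC(=O)c1ccc2c(c1)C[C@@H](O)[C@@](C)(CCC=C(C)C)O2 | intermediate
11 | methyl (2R,3R)-3-acetoxy-2-methyl-2-(4-methylpent-3-en-1-yl)-3,4-dihydro-2H-chromene-6-carboxylate | COC(=O)c1ccc2c(c1)C[C@@H](OC(C)=O)[C@@](C)(CCC=C(C)C)O2 | intermediate
12 | methyl (2R,3R)-3-acetoxy-2-[4-hydroxy-4-methyl-3-(phenylselanyl)pentyl]-2-methyl-3,4-dihydro-2H-chromene-6-carboxylate (both epimers at the selenium-bearing carbon) | COC(=O)c1ccc2c(c1)C[C@@H](OC(C)=O)[C@@](C)(CCC([Se]c3ccccc3)C(C)(C)O)O2 | intermediate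
13 | methyl (2R,3R)-3-acetoxy-2-[4-hydroxy-4-methyl-3-(phenylseleninyl)pentyl]-2-methyl-3,4-dihydro-2H-chromene-6-carboxylate | COC(=O)c1ccc2c(c1)C[C@@H](OC(C)=O)[C@@](C)(CCC([Se](=O)c3ccccc3)C(C)(C)O)O2 | intermediate
14 | methyl (2R,3R)-3-acetoxy-2-[(2E)-4-hydroxy-4-methylpent-2-en-1-yl]-2-methyl-3,4-dihydro-2H-chromene-6-carboxylate | COC(=O)c1ccc2c(c1)C[C@@H](OC(C)=O)[C@@](C)(C/C=C/C(C)(C)O)O2 | target

**Step count.** Total: 5 steps. Longest linear sequence: 5 steps (1 → 4 → 7 → 10 → 11 → 14); 4 steps from (R)-linalool.

**Steps most likely to fail**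

1. Step 3. The diboration may stall at the vinyl group next to the fully substituted carbon, or the borylplatinum intermediate may lose aryloxide by β-elimination. The ligand may also control the face of the alkene only partly, and the ester may be hydrolysed or the boronate protodeboronated in the coupling stage. The fallback sets out from 7 and comes back at 10, and closes the same aryl–CH2 bond by enolate arylation. A catalyst-controlled Wacker oxidation of the vinyl group (PdCl2(quinox) with quinox = 2-(4,5-dihydro-1,3-oxazol-2-yl)quinoline, AgSbF6, aqueous tBuOOH, CH2Cl2, rt) should give the methyl ketone methyl 3-bromo-4-{[(3R)-3,7-dimethyl-2-oxooct-6-en-3-yl]oxy}benzoate F1. Intramolecular palladium-catalysed α-arylation of its only enolisable position (Pd2(dba)3, XPhos, K3PO4, toluene, 80 °C) should then give methyl (2R)-2-methyl-2-(4-methylpent-3-en-1-yl)-3-oxo-3,4-dihydro-2H-chromene-6-carboxylate F2. Corey–Bakshi–Shibata reduction ((S)-2-methyl-CBS-oxazaborolidine, BH3·SMe2, THF, −20 °C), with the quaternary C2 acting as the large group, is expected to deliver the (3R) alcohol 10.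

2. Step 2. The base may deprotonate the position ortho to iodine and form an aryne, with loss of regiocontrol. The wrong aryl ligand may be transferred, or the tertiary alkoxide may transesterify the methyl ester. The fallback sets out from 5 and comes back at 7, and replaces the iodonium coupling by nucleophilic aromatic substitution on an aldehyde-activated fluoride. Linalool is deprotonated with KN(SiMe3)2 in THF and treated with 3-bromo-4-fluorobenzaldehyde (−20 °C to rt) to give 3-bromo-4-{[(3R)-3,7-dimethylocta-1,6-dien-3-yl]oxy}benzaldehyde F3. Pinnick oxidation (NaClO2, NaH2PO4, 2-methylbut-2-ene, tBuOH/H2O) should give 3-bromo-4-{[(3R)-3,7-dimethylocta-1,6-dien-3-yl]oxy}benzoic acid F4. O-Methylation (MeI, K2CO3, DMF) then gives 7.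

3. Step 5. The seleniranium ion may be opened with poor regiocontrol. Seleninic acid and peroxide may epoxidise the new alkene, or the tertiary allylic alcohol may ionise under the acidic first stage. The fallback sets out from 11 and comes back at 14, and avoids selenium by a Schenck ene reaction. Photooxygenation (O2, tetraphenylporphyrin, visible light, CH2Cl2, 0 °C) should give the tertiary allylic hydroperoxide methyl (2R,3R)-3-acetoxy-2-[(2E)-4-hydroperoxy-4-methylpent-2-en-1-yl]-2-methyl-3,4-dihydro-2H-chromene-6-carboxylate F5. The ene reaction also forms the regioisomer methyl (2R,3R)-3-acetoxy-2-(3-hydroperoxy-4-methylpent-4-en-1-yl)-2-methyl-3,4-dihydro-2H-chromene-6-carboxylate F6, which is removed by chromatography. Reduction of F5 with PPh3 (CH2Cl2, 0 °C) gives 14.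

**Further compounds**
F1 | step 3 | methyl 3-bromo-4-{[(3R)-3,7-dimethyl-2-oxooct-6-en-3-yl]oxy}benzoate | CC(C)=CCC[C@@](C)(Oc1ccc(C(=O)OC)cc1Br)C(C)=O
F2 | step 3 | methyl (2R)-2-methyl-2-(4-methylpent-3-en-1-yl)-3-oxo-3,4-dihydro-2H-chromene-6-carboxylate | COC(=O)c1ccc2c(c1)CC(=O)[C@@](C)(CCC=C(C)C)O2
F3 | step 2 | 3-bromo-4-{[(3R)-3,7-dimethylocta-1,6-dien-3-yl]oxy}benzaldehyde | CC(C)=CCC[C@@](C)(Oc1ccc(C=O)cc1Br)C=C
F4 | step 2 | 3-bromo-4-{[(3R)-3,7-dimethylocta-1,6-dien-3-yl]oxy}benzoic acid | CC(C)=CCC[C@@](C)(Oc1ccc(C(=O)O)cc1Br)C=C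
F5 | step 5 | methyl (2R,3R)-3-acetoxy-2-[(2E)-4-hydroperoxy-4-methylpent-2-en-1-yl]-2-methyl-3,4-dihydro-2H-chromene-6-carboxylate | COC(=O)c1ccc2c(c1)C[C@@H](OC(C)=O)[C@@](C)(C/C=C/C(C)(C)OO)O2
F6 | step 5 | methyl (2R,3R)-3-acetoxy-2-(3-hydroperoxy-4-methylpent-4-en-1-yl)-2-methyl-3,4-dihydro-2H-chromene-6-carboxylate | COC(=O)c1ccc2c(c1)C[C@@H](OC(C)=O)[C@@](C)(CCC(OO)C(C)=C)O2
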